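Two chemists argue over one flask.

| setting | Tuesday's | flask |
|---|---|---|
| Z | 2.9 M | 2.9 M |
| X | 0.70 equiv | 0.700 equiv |
| L | 0.1 mol% | 0.1 mol% |
| remark | the very flask that is asked about, followed so far |  |
| time |  | 12 min |

- Tuesday's (time / min: E / %, G / %): 0.200: 37.1, 2.8; 0.667: 55.0, 5.2; 1.00: 57.1, 5.6; 1.50: 59.2, 7.7; 2.50: 57.9, 8.8

(readings scatter by 0.5 percentage points)

* ratio of E to G at 0.80 s
* ratio of E to G at 25 s
* ratio of E to G at 12 min

- what is said of E includes D
- D is a solid; its amount is given per volume of the solution
- the earlier runs were read with a standard deviation of 0.5 percentage points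
- what may be going on: Z + X <-> E; Z + X <-> G; E + L <-> G + L; 2 L <-> Q; D <-> E

Each E or G costs one X, and X is the limiting reagent, so E and G together cannot pass 70.0% of the Z charged. E as read includes the crystals D.

The first chemist looks at the ratio of E to G in Tuesday's run, which falls from 13.3 at 0.200 min to 6.58 at 2.50 min. She also sees E go from 59.2% to 57.9% over the last two readings. She concludes that E is leaking into G, a step that costs no X, so the ceiling does not bind it.

Her forecast for this flask is 14 at 0.80 s, 12 at 25 s and 2 at 12 min. For the last she writes: “extrapolating 9.5 min more gives E about 45 and G about 23, so about 2”.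

The second chemist takes a longer stretch of Tuesday's run. From 1.00 min to 2.50 min, G gained 3.2 percentage points, more than the 0.8 points by which E changed, and the readings scatter by 0.5 points. Meanwhile E and G together rose from 62.7% to 66.7%. So she reads X as still being spent, and by whichever way G is made, she holds E and G together under the ceiling.

Her quantity is the room for G, the X charge less the E held, which here reads 12.1% of the Z charged. If E stays at that reading, G can fill this room and no more, and the ratio at 12 min stays at or above 4.79. That is her own reckoning, and it differs from the forecast.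

The simulation gives 16.9 at 0.80 s, 11.3 at 25 s and 5.71 at 12 min.

    Z + X ⇌ E (K = 0.590 M⁻¹, k = 0.0320 M⁻¹ s⁻¹)
    Z + X ⇌ G (K = 2.80 M⁻¹, k = 0.00130 M⁻¹ s⁻¹)
    E + L ⇌ G + L, rate k3*[L]*[E] forward; the back reaction follows from the equilibrium constant (k = 16.0 M⁻¹ s⁻¹)
    2 L ⇌ Q (K = 260 M⁻¹, k = 12.0 M⁻¹ s⁻¹)
    D ⇌ E, rate k5*(cs5 - [E]) while solid is left; crystals form when [E] > cs5 (solubility = 0.0610 M, k = 1.70 s⁻¹)

The leak view keeps the early part of this flask, where its 12 at 25 s stands near 11.3. At 12 min this flask holds E 56.5%, G 9.89% and X 5.2% of its own charge, and its ratio 5.71 lies above the floor of 4.79, with G inside the room of 12.1%. The neighbouring flask with 0.420 equiv of X ends with E 30.1%, so its room is 11.9%, about the same, and its floor is 2.53. Its G stands at 9.86%, and its ratio at 12 min is 3.05, above that floor.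

The runs were computed with constants of no real substance.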